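**Retrosynthetic overview**
1. The 14-membered carbocycle is closed last, at C14–C1, by a Nozaki–Hiyama–Kishi reaction of a 2-iodoalkene with an aldehyde; this also creates the C14 carbinol and the exocyclic methylene.
2. The δ-lactone (ring atoms O, C16, C15, C8, C9, C10) is made in one pot from the acyclic C6 propionate 16: an Ireland–Claisen shift forms C15–C8, then the freed carboxylate opens the 10,11-epoxide to form O–C10.
3. Feature used: C8 and C10 are 1,3-related on the carbocycle and C11 carries the tertiary hydroxyl, so C10/C11 are a latent E-trisubstituted epoxide. A propionate on the allylic C6 oxygen across an E C7=C8 alkene is relayed to C8, five atoms from C10, and the all-equatorial 3,4,6-substituted lactone is also the thermodynamic C15 epimer.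
4. Propionate 16 comes from enal 4 (C1–C6, from pent-4-yn-1-ol) and epoxy alkyne 11 (C7–C14, from geranyl acetate) by asymmetric alkenylzinc addition, matched Sharpless epoxidation and acylation.
5. Ring order: 10,11-oxirane, 4,5-oxirane, δ-lactone (consuming the 10,11-oxirane), carbocycle.

Key step: step 11

Remark on numbering: ring carbons are C1–C14, with C1 bearing the exocyclic methylene C18, C4/C5 the oxirane (C19 on C5), C8 bearing C15, C10 bearing the lactone oxygen, C11 the tertiary carbinol (C20) and C14 the allylic carbinol; the lactone is O–C16(=O)–C15(C17). The target is (4S,5S,8R,10R,11S,14S,15S); C5 reads R in 16 and 17 and C8 reads S while C6=C7 is present, for priority reasons only.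
Remark (assumption): (−)-MIB, (2S)-3-exo-morpholinoisoborneol, is taken to direct the alkenyl group to the Si face of enal 4, the sense this ligand shows with other aldehydes.

**Route**

Step 1
Reactants: 1 pent-4-yn-1-ol
Product: 2 4-iodopent-4-en-1-ol
Conditions: NaI, Me3SiCl, H2O, MeCN, 25 °C
Reagents that add atoms: sodium iodide, [Na+].[I-]
Why: Markovnikov hydroiodination of the terminal alkyne by HI formed in the flask should give the 2-iodo-1-alkene, the transiently silylated hydroxyl being freed on aqueous work-up.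

Step 2
Reactants: 2 4-iodopent-4-en-1-ol
Product: 3 4-iodopent-4-enal
Conditions: TEMPO (cat.), PhI(OAc)2, CH2Cl2, 25 °C
Reagents that add atoms: none
Why: TEMPO-catalysed oxidation of the primary alcohol should stop at the aldehyde and leave the iodoalkene alone.

Step 3
Reactants: 3 4-iodopent-4-enal
Product: 4 (E)-6-iodo-2-methylhepta-2,6-dienal
Conditions: Ph3P=C(Me)CHO, toluene, 90 °C
Reagents that add atoms: 2-(triphenylphosphoranylidene)propanal, CC(C=O)=P(c1ccccc1)(c1ccccc1)c1ccccc1
Why: Wittig olefination with the stabilised α-methyl ylide should give the E-configured trisubstituted enal.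

Step 4
Reactants: 5 geranyl acetate
Product: 6 (E)-4-methyl-6-oxohex-2-en-1-yl acetate
Conditions: O3 (1 equiv.), CH2Cl2, pyridine, −78 °C; then Me2S
Reagents that add atoms: ozone, [O-][O+]=O
Why: Ozonolysis should cleave the electron-rich 6,7-alkene selectively because the 2,3-alkene is deactivated by the allylic acetate.

Step 5
Reactants: 6 (E)-4-methyl-6-oxohex-2-en-1-yl acetate
Product: 8 (E)-6,6-dimethoxy-3-methylhex-2-en-1-ol, via acetal acetate 7 (not isolated)
Conditions: HC(OMe)3, MeOH, PPTS (cat.), 25 °C; then K2CO3, 25 °C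
Reagents that add atoms: trimethyl orthoformate, COC(OC)OC; methanol, CO
Why: Acid-catalysed acetalisation masks the aldehyde and carbonate-mediated transesterification in the same flask removes the acetate.

Step 6
Reactants: 8 (E)-6,6-dimethoxy-3-methylhex-2-en-1-ol
Product: 9 [(2S,3S)-3-(3,3-dimethoxypropyl)-3-methyloxiran-2-yl]methanol
Conditions: Ti(OiPr)4 (cat.), L-(+)-diethyl tartrate (cat.), t-BuOOH, 4 Å MS, CH2Cl2, −20 °C
Reagents that add atoms: tert-butyl hydroperoxide, CC(C)(C)OO
Why: Sharpless asymmetric epoxidation with the L-(+)-tartrate should give the (2S,3S)-epoxy alcohol, the sense known for geraniol, which sets the configurations that become C10 and C11.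

Step 7
Reactants: 9 [(2S,3S)-3-(3,3-dimethoxypropyl)-3-methyloxiran-2-yl]methanol
Product: 11 (2S,3S)-3-(3,3-dimethoxypropyl)-3-methyl-2-(prop-2-yn-1-yl)oxirane, via epoxy triflate 10 (not isolated)
Conditions: Tf2O, 2,6-lutidine, CH2Cl2, −78 °C; then HC≡CLi (from HC≡CH, n-BuLi), THF/DMPU, −78 → −30 °C
Reagents that add atoms: lithium acetylide, [Li]C#C
Why: SN2 alkynylation of the primary triflate should be faster than attack on the hindered trisubstituted epoxide, so C7–C9 are installed with the oxirane intact.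

Step 8
Reactants: 11 (2S,3S)-3-(3,3-dimethoxypropyl)-3-methyl-2-(prop-2-yn-1-yl)oxirane; 4 (E)-6-iodo-2-methylhepta-2,6-dienal
Product: 14 (2E,4S,5E)-1-[(2S,3S)-3-(3,3-dimethoxypropyl)-3-methyloxiran-2-yl]-9-iodo-5-methyldeca-2,5,9-trien-4-ol, via alkenylborane 12 (not isolated), via alkenylzinc 13 (not isolated)
Conditions: Cy2BH, toluene, 0 → 25 °C; Et2Zn, −78 °C; (−)-MIB (cat.); then 4, −20 °C; aq. NH4Cl
Reagents that add atoms: none
Why: Syn hydroboration gives the E-alkenylborane, boron-to-zinc exchange gives the alkenylzinc, and its amino-alcohol-catalysed 1,2-addition to the enal (catalytic asymmetric alkenylzinc addition) forms C6–C7 and should set C6 as (S) by ligand-controlled Si-face attack.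

Step 9
Reactants: 14 dienol
Product: 15 (1S,2E)-4-[(2S,3S)-3-(3,3-dimethoxypropyl)-3-methyloxiran-2-yl]-1-[(2S,3S)-3-(3-iodobut-3-en-1-yl)-2-methyloxiran-2-yl]but-2-en-1-ol
Conditions: Ti(OiPr)4 (cat.), L-(+)-diisopropyl tartrate (cat.), t-BuOOH, 4 Å MS, CH2Cl2, −25 °C
Reagents that add atoms: tert-butyl hydroperoxide, CC(C)(C)OO
Why: In this Sharpless asymmetric epoxidation the (6S) carbinol and the L-(+)-tartrate are the matched pair for the trisubstituted C4=C5 arm and the mismatched pair for the C7=C8 arm, so the 4,5-epoxide should form alone, anti (erythro) to the C6 hydroxyl, as (4S,5S).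

Step 10
Reactants: 15 bis-epoxy alcohol
Product: 16 (1S,2E)-4-[(2S,3S)-3-(3,3-dimethoxypropyl)-3-methyloxiran-2-yl]-1-[(2R,3S)-3-(3-iodobut-3-en-1-yl)-2-methyloxiran-2-yl]but-2-en-1-yl propanoate
Conditions: (EtCO)2O, Et3N, DMAP (cat.), CH2Cl2, 0 → 25 °C
Reagents that add atoms: propionic anhydride, CCC(=O)OC(=O)CC
Why: DMAP-catalysed acylation of the hindered secondary alcohol installs the propionate without touching a stereocentre.

Step 11
Reactants: 16 C6 propionate
Product: 20 (3S,4S,6R)-6-[(2S)-2-hydroxy-5,5-dimethoxypentan-2-yl]-4-{(E)-2-[(2S,3S)-3-(3-iodobut-3-en-1-yl)-2-methyloxiran-2-yl]ethenyl}-3-methyloxan-2-one, via ketene acetal 17 (not isolated), via silyl ester 18 (not isolated), via epoxy acid 19 (not isolated)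
Conditions: LiN(iPr)2, THF, −78 °C; Me3SiCl/Et3N (1:2), −78 → 25 °C; then H2O, 50 °C
Reagents that add atoms: none
Why: Kinetic deprotonation in THF and O-silylation give the (E)-ketene acetal 17 (methyl cis to the allylic oxygen), which undergoes the Ireland–Claisen [3,3] shift through a chair with the bulky oxiranyl group at C6 equatorial, forming C15–C8 and the E C6=C7 alkene; water then hydrolyses silyl ester 18, and acid 19, as its triethylammonium (lithium) carboxylate, opens the 10,11-epoxide at C10 to form O–C10. The closest known reaction types are the Ireland–Claisen rearrangement of secondary E-allylic propionates and the hydroxy-lactonisation of epoxy acids. The only ring closed, the δ-lactone, forms in the 6-exo-tet mode with SN2 inversion at C10. C8 is controlled by 1,3-chirality transfer from the (6S) carbinol across the E alkene, C15 by the ketene acetal geometry (E acetal plus E alkene gives the anti, 3,4-trans relationship), C10 by inversion of the (10S) epoxide carbon, and C11 keeps its epoxide configuration as the tertiary alcohol. The step needs the carboxylate to choose C10 of the 10,11-epoxide: after the shift it sits five atoms from the secondary C10, which favours 6-exo attack over 7-endo attack at quaternary C11, while the 4,5-epoxide is reachable only through 7- or 8-membered closures or an SN2' path and the non-acidic medium keeps this allylic epoxide from ionising. Because the all-equatorial lactone is the thermodynamic C15 epimer, any minor syn isomer can be converged by base equilibration.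

Step 12
Reactants: 20 unsaturated hydroxy lactone
Product: 21 (3S,4R,6R)-6-[(2S)-2-hydroxy-5,5-dimethoxypentan-2-yl]-4-{2-[(2S,3S)-3-(3-iodobut-3-en-1-yl)-2-methyloxiran-2-yl]ethyl}-3-methyloxan-2-one
Conditions: 2-nitrobenzenesulfonohydrazide, Et3N, CH2Cl2, 25 °C
Reagents that add atoms: none
Why: Diimide formed in the flask transfers H2 in a concerted syn fashion to the only 1,2-disubstituted alkene, while the electron-poor iodoalkene is inert and the epoxide is not hydrogenolysed as it would be over a metal catalyst.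

Step 13
Reactants: 21 saturated hydroxy lactone
Product: 22 (3S,4R,6R)-6-[(2S)-5,5-dimethoxy-2-(triethylsilyloxy)pentan-2-yl]-4-{2-[(2S,3S)-3-(3-iodobut-3-en-1-yl)-2-methyloxiran-2-yl]ethyl}-3-methyloxan-2-one
Conditions: Et3SiOTf, 2,6-lutidine, CH2Cl2, −78 °C
Reagents that add atoms: triethylsilyl trifluoromethanesulfonate, CC[Si](CC)(CC)OS(=O)(=O)C(F)(F)F
Why: Low-temperature silylation of the tertiary C11 alcohol keeps it from closing to a five-membered lactol with the C14 aldehyde that is unmasked next.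

Step 14
Reactants: 22 silyl ether acetal
Product: 23 (4S)-4-[(2R,4R,5S)-4-{2-[(2S,3S)-3-(3-iodobut-3-en-1-yl)-2-methyloxiran-2-yl]ethyl}-5-methyl-6-oxooxan-2-yl]-4-(triethylsilyloxy)pentanal
Conditions: PPTS (cat.), acetone/H2O, 40 °C
Reagents that add atoms: water, O
Why: Mild acid-catalysed hydrolysis of the dimethyl acetal should free the C14 aldehyde while the isolated trisubstituted epoxide, the tertiary silyl ether and the lactone survive.

Step 15
Reactants: 23 iodoalkene aldehyde
Product: 25 11-O-triethylsilyl ether of the target, via alkenylchromium 24 (not isolated)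
Conditions: CrCl2, NiCl2 (cat.), DMSO/THF, 25 °C, 2 mM
Reagents that add atoms: none
Why: In this Nozaki–Hiyama–Kishi reaction, nickel-catalysed formation of alkenylchromium 24 and its intramolecular addition to the aldehyde close the 14-membered ring and should set C14 as (S) under control of the macrocyclic transition state, which makes C14 the least secure stereocentre of the route.

Step 16
Reactants: 25 11-O-triethylsilyl ether of the target
Product: 26 target cembranolide
Conditions: Bu4NF, AcOH, THF, 0 → 25 °C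
Reagents that add atoms: none
Why: Buffered fluoride removes the tertiary triethylsilyl ether without affecting lactone, epoxide or allylic alcohol and should give the target.

**Compound list**

1 | pent-4-yn-1-ol | C#CCCCO | starting material
2 | 4-iodopent-4-en-1-ol | C=C(I)CCCO | intermediate
3 | 4-iodopent-4-enal | C=C(I)CCC=O | intermediate
4 | (E)-6-iodo-2-methylhepta-2,6-dienal | C=C(I)CC/C=C(\C)C=O | intermediate
5 | geranyl acetate, (E)-3,7-dimethylocta-2,6-dien-1-yl acetate | CC(C)=CCC/C(C)=C/COC(C)=O | starting material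
6 | (E)-4-methyl-6-oxohex-2-en-1-yl acetate | CC(=O)OC/C=C(C)/CCC=O | intermediate
7 | (E)-6,6-dimethoxy-3-methylhex-2-en-1-yl acetate | CC(=O)OC/C=C(C)/CCC(OC)OC | intermediate
8 | (E)-6,6-dimethoxy-3-methylhex-2-en-1-ol | OC/C=C(C)/CCC(OC)OC | intermediate
9 | [(2S,3S)-3-(3,3-dimethoxypropyl)-3-methyloxiran-2-yl]methanol | OC[C@@H]1O[C@@]1(C)CCC(OC)OC | intermediate
10 | [(2S,3S)-3-(3,3-dimethoxypropyl)-3-methyloxiran-2-yl]methyl trifluoromethanesulfonate | O=S(=O)(OC[C@@H]1O[C@@]1(C)CCC(OC)OC)C(F)(F)F | intermediate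
11 | (2S,3S)-3-(3,3-dimethoxypropyl)-3-methyl-2-(prop-2-yn-1-yl)oxirane | C#CC[C@@H]1O[C@@]1(C)CCC(OC)OC | intermediate
12 | dicyclohexyl{(1E)-3-[(2S,3S)-3-(3,3-dimethoxypropyl)-3-methyloxiran-2-yl]prop-1-en-1-yl}borane | C1CCCCC1B(/C=C/C[C@@H]2O[C@@]2(C)CCC(OC)OC)C1CCCCC1 | intermediate
13 | ethyl{(1E)-3-[(2S,3S)-3-(3,3-dimethoxypropyl)-3-methyloxiran-2-yl]prop-1-en-1-yl}zinc | CC[Zn]/C=C/C[C@@H]1O[C@@]1(C)CCC(OC)OC | intermediate
14 | (2E,4S,5E)-1-[(2S,3S)-3-(3,3-dimethoxypropyl)-3-methyloxiran-2-yl]-9-iodo-5-methyldeca-2,5,9-trien-4-ol | C=C(I)CC/C=C(\C)[C@@H](O)/C=C/C[C@@H]1O[C@@]1(C)CCC(OC)OC | intermediate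
15 | (1S,2E)-4-[(2S,3S)-3-(3,3-dimethoxypropyl)-3-methyloxiran-2-yl]-1-[(2S,3S)-3-(3-iodobut-3-en-1-yl)-2-methyloxiran-2-yl]but-2-en-1-ol | C=C(I)CC[C@@H]1O[C@@]1(C)[C@@H](O)/C=C/C[C@@H]2O[C@@]2(C)CCC(OC)OC | intermediate
16 | (1S,2E)-4-[(2S,3S)-3-(3,3-dimethoxypropyl)-3-methyloxiran-2-yl]-1-[(2R,3S)-3-(3-iodobut-3-en-1-yl)-2-methyloxiran-2-yl]but-2-en-1-yl propanoate | C=C(I)CC[C@@H]1O[C@@]1(C)[C@@H](OC(=O)CC)/C=C/C[C@@H]2O[C@@]2(C)CCC(OC)OC | intermediate
17 | (E)-O-trimethylsilyl ketene acetal of 16 (methyl cis to the allylic oxygen) | C=C(I)CC[C@@H]1O[C@@]1(C)[C@@H](O/C(O[Si](C)(C)C)=C\C)/C=C/C[C@@H]2O[C@@]2(C)CCC(OC)OC | intermediate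
18 | trimethylsilyl (2S,3S,4E)-3-{[(2S,3S)-3-(3,3-dimethoxypropyl)-3-methyloxiran-2-yl]methyl}-5-[(2S,3S)-3-(3-iodobut-3-en-1-yl)-2-methyloxiran-2-yl]-2-methylpent-4-enoate | C=C(I)CC[C@@H]1O[C@@]1(C)/C=C/[C@@H]([C@H](C)C(=O)O[Si](C)(C)C)C[C@@H]2O[C@@]2(C)CCC(OC)OC | intermediate
19 | (2S,3S,4E)-3-{[(2S,3S)-3-(3,3-dimethoxypropyl)-3-methyloxiran-2-yl]methyl}-5-[(2S,3S)-3-(3-iodobut-3-en-1-yl)-2-methyloxiran-2-yl]-2-methylpent-4-enoic acid | C=C(I)CC[C@@H]1O[C@@]1(C)/C=C/[C@@H]([C@H](C)C(=O)O)C[C@@H]2O[C@@]2(C)CCC(OC)OC | intermediate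
20 | (3S,4S,6R)-6-[(2S)-2-hydroxy-5,5-dimethoxypentan-2-yl]-4-{(E)-2-[(2S,3S)-3-(3-iodobut-3-en-1-yl)-2-methyloxiran-2-yl]ethenyl}-3-methyloxan-2-one | C=C(I)CC[C@@H]1O[C@@]1(C)/C=C/[C@@H]2C[C@@H](OC(=O)[C@H]2C)[C@@](C)(O)CCC(OC)OC | intermediate
21 | (3S,4R,6R)-6-[(2S)-2-hydroxy-5,5-dimethoxypentan-2-yl]-4-{2-[(2S,3S)-3-(3-iodobut-3-en-1-yl)-2-methyloxiran-2-yl]ethyl}-3-methyloxan-2-one | C=C(I)CC[C@@H]1O[C@@]1(C)CC[C@@H]2C[C@@H](OC(=O)[C@H]2C)[C@@](C)(O)CCC(OC)OC | intermediate
22 | (3S,4R,6R)-6-[(2S)-5,5-dimethoxy-2-(triethylsilyloxy)pentan-2-yl]-4-{2-[(2S,3S)-3-(3-iodobut-3-en-1-yl)-2-methyloxiran-2-yl]ethyl}-3-methyloxan-2-one | C=C(I)CC[C@@H]1O[C@@]1(C)CC[C@@H]2C[C@@H](OC(=O)[C@H]2C)[C@@](C)(O[Si](CC)(CC)CC)CCC(OC)OC | intermediate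
23 | (4S)-4-[(2R,4R,5S)-4-{2-[(2S,3S)-3-(3-iodobut-3-en-1-yl)-2-methyloxiran-2-yl]ethyl}-5-methyl-6-oxooxan-2-yl]-4-(triethylsilyloxy)pentanal | C=C(I)CC[C@@H]1O[C@@]1(C)CC[C@@H]2C[C@@H](OC(=O)[C@H]2C)[C@@](C)(O[Si](CC)(CC)CC)CCC=O | intermediate
24 | alkenylchromium dichloride formed from 23 at C1 (iodine replaced by CrCl2) | C=C([Cr](Cl)Cl)CC[C@@H]1O[C@@]1(C)CC[C@@H]2C[C@@H](OC(=O)[C@H]2C)[C@@](C)(O[Si](CC)(CC)CC)CCC=O | intermediate
25 | 11-O-triethylsilyl ether of the target, (4S,5S,8R,10R,11S,14S,15S) | C=C1CC[C@@H]2O[C@@]2(C)CC[C@@H]2C[C@@H](OC(=O)[C@H]2C)[C@@](C)(O[Si](CC)(CC)CC)CC[C@@H]1O | intermediate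
26 | target cembranolide CNP0262409.2: 4,5-epoxy-11,14-dihydroxy-1(18)-ene 16,10-δ-lactone, (4S,5S,8R,10R,11S,14S,15S) | C=C1CC[C@@H]2O[C@@]2(C)CC[C@@H]2C[C@@H](OC(=O)[C@H]2C)[C@@](C)(O)CC[C@@H]1O | target

**Step count and risks**

Total steps: 16. Longest linear sequence: 13 steps (steps 4–16, from geranyl acetate); the enal arm is 3 steps.

Steps most likely to fail:

Step 15. The intramolecular addition may show poor facial selectivity at C14, since only the macrocyclic transition state controls it, or ring closure may lose to protodeiodination at high dilution. The fallback sets out from 25 obtained as a C14 epimer mixture and comes back at 25. The mixture is oxidised with Dess–Martin periodinane to the macrocyclic α-methylene 14-ketone F4. This is reduced under Corey–Bakshi–Shibata control, (R)-2-methyl-CBS-oxazaborolidine with catecholborane at −78 °C, the alkenyl group acting as the large substituent, to return (14S)-25.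

Step 11. The amide base may attack the allylic 4,5-epoxide or erode the ketene acetal geometry, the rearrangement may leak through a boat, or the carboxylate may be captured at the wrong epoxide carbon. The fallback sets out from 15 and comes back at 20. Johnson–Claisen rearrangement of 15 with triethyl orthopropionate and catalytic propionic acid gives, with the same chair-controlled transfer of the C6 configuration to C8, ethyl ester F3 as a C15 epimer mixture. Saponification with LiOH in aqueous THF and neutralisation let the carboxylate close onto the 10,11-epoxide. DBU then equilibrates C15 to the equatorial epimer, which is 20.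

Step 7. The epoxy triflate may decompose, or the acetylide may open or eliminate the epoxide instead of displacing the triflate. The fallback sets out from 8 and comes back at 11, bypassing steps 6 and 7. Alcohol 8 is converted with CBr4/PPh3 into allylic bromide F1, which is coupled with ethynylmagnesium bromide under CuI catalysis to 1,4-enyne F2. Shi epoxidation of the trisubstituted alkene with the enantiomer of the fructose-derived ketone (KHSO5 as oxidant, carbonate buffer) then gives 11.

Further compounds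
F1 | step 7 | (E)-1-bromo-6,6-dimethoxy-3-methylhex-2-ene | COC(OC)CC/C(C)=C/CBr
F2 | step 7 | (E)-8,8-dimethoxy-5-methyloct-4-en-1-yne | C#CC/C=C(C)/CCC(OC)OC
F3 | step 11 | ethyl (3S,4E)-3-{[(2S,3S)-3-(3,3-dimethoxypropyl)-3-methyloxiran-2-yl]methyl}-5-[(2S,3S)-3-(3-iodobut-3-en-1-yl)-2-methyloxiran-2-yl]-2-methylpent-4-enoate, C2 epimer mixture | C=C(I)CC[C@@H]1O[C@@]1(C)/C=C/[C@@H](C(C)C(=O)OCC)C[C@@H]2O[C@@]2(C)CCC(OC)OC
F4 | step 15 | 14-oxo analogue of 25 (macrocyclic α-methylene ketone) | C=C1CC[C@@H]2O[C@@]2(C)CC[C@@H]2C[C@@H](OC(=O)[C@H]2C)[C@@](C)(O[Si](CC)(CC)CC)CCC1=O
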